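All runs were computed with constants of no real substance.

Take the logarithm of the substrate left, follow its fall per hour and divide by the partner present. With a rate that goes with substrate and partner, and with the working catalyst unchanged, this number stays the same whatever the substrate does.

all flasks: free catalyst 5.5 mM; added ligand 3.1 mM

| run | substrate | partner | remark | time |
|---|---|---|---|---|
| Saturday's | 0.11 M | 0.44 M | run made earlier |  |
| Tuesday's | 0.11 M | 0.22 M | run made earlier |  |
| Thursday's | 0.11 M | 0.88 M | run made earlier |  |
| north-west | 0.11 M (fed, over 4.0 h) | 0.440 M | all else is in the flask from the start; the feed brings no volume worth counting | 5.0 h |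
| north-east | 0.11 M | 0.440 M (fed, over 4.0 h) | all else is in the flask from the start; the feed brings no volume worth counting | 5.0 h |
| south-east | 0.11 M | 0.440 M | everything together at the start | 5.0 h |

| run | time / h | product / % | substrate / % |
|---|---|---|---|
| Saturday's | 0.250 | 90 | 10 |
| Saturday's | 0.833 | 94 | 3 |
| Saturday's | 1.33 | 96 | 0 |
| Saturday's | 2.00 | 97 | 0 |
| Saturday's | 3.00 | 101 | 1 |
| Tuesday's | 0.500 | 79 | 25 |
| Tuesday's | 1.50 | 89 | 8 |
| Tuesday's | 3.00 | 95 | 2 |
| Tuesday's | 4.00 | 94 | 3 |
| Tuesday's | 6.00 | 100 | 2 |
| Thursday's | 0.500 | 99 | 1 |
| Thursday's | 0.833 | 98 | 0 |
| Thursday's | 1.50 | 97 | 1 |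
| Thursday's | 3.00 | 99 | 0 |
| Thursday's | 6.00 | 97 | 3 |

(standard deviation of a reading: 2 percentage points)

- the flask that comes out highest in amount of product, in percent of the substrate charged, or "all alike" when all lie within 1.5 percentage points (north-west / north-east / south-east / all alike)
- product at the end, in percent of the substrate charged, north-west
- product at the end, in percent of the substrate charged, north-east
- product at the end, in percent of the substrate charged, south-east



Read that number from Tuesday's run between 0.500 h and 1.50 h, counting one partner per substrate: 8.89 M⁻¹ h⁻¹. Call it the working rate. Saturday's first reading gives 23.6 M⁻¹ h⁻¹, so as read, it is higher early on. Within each run time and conversion rose together, so a fall within one run does not by itself tell which of the two brought it down.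

Now turn the question round: what must hold for north-west to match south-east? Reckon with a steady rate: during the feed, substrate in north-west stands where feed meets consumption, a share of the charge equal to one over hourly fall times feed time. After the feed, let it decay exponentially. With partner near 0.330 M, Tuesday's rate gives an hourly fall (a pseudo-first-order rate constant) of 2.93 h⁻¹, and this reckoning leaves 0.453% of the substrate charged in north-west at the end. Take half that rate, an hourly fall of 1.47 h⁻¹, and the reckoning leaves 3.93%, outside the margin of 1.5 percentage points. So a fall of the rate by a factor 2 is enough to take north-west out of the margin, and the fall read between the two runs is larger. I would therefore expect north-west to fall behind if the rate follows time.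

The forecast gave 98% for north-west, 99% for north-east and 99.5% for south-east, so all alike, reading the slowing as “in step with conversion rather than time”.

North-west gave 77.3%, north-east 85.9% and south-east >99.9%, so the highest is south-east.

    free catalyst → spent catalyst B (k = 2.39 × 10⁻⁴ s⁻¹)
    free catalyst + added ligand ⇌ idle complex, settled at all times (K = 739 M⁻¹)
    2 free catalyst → spent catalyst A (k = 0.528 M⁻¹ s⁻¹)
    substrate + partner + free catalyst → product + free catalyst, rate k4*[substrate]*[partner]*[free catalyst]/(1 + ([substrate]/sat4)) (0.193 M, k = 5.32 M⁻² s⁻¹)

In north-west, half of what free catalyst lost in pairs up to the end was over by 0.110 h, and half of the product step's turnover up to the end by 2.16 h, later. Substrate and partner over the last hour in north-west give a working rate of 1.01 M⁻¹ h⁻¹, far below the 8.89 M⁻¹ h⁻¹ read on Tuesday. Take a neighbour, north-west with 1.1 M of partner, where free catalyst at the end again stands at 0.927% of its charge: that rate gives an hourly fall of 1.00 h⁻¹, and the same reckoning leaves 9.20% of the substrate charged. The simulated neighbour ends with 5.00% substrate and 95.0% product.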